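Which set-up turns the most Jy into Ju, given that the catalyst Lx first makes Yx from Jy, then binds Yx as LxYx, and LxYx with Xa gives Ju?

all flasks: Xa 0.154 M; Lx 0.31 mM; Rx 88 µM

| run | Jy | remark | time |
|---|---|---|---|
| maple | 0.14 M | one stirred flow tank at steady state, fed with the mixture as stated, mean residence time 80 min |  |
| larch | 0.14 M | everything together in a closed stirred flask, run for 80 min | 80 min |
| elm | 0.14 M | a single well-mixed tank run continuously and read at steady state, 400 min in it on average |  |
| birch | 0.14 M (fed, over 64.0 min) | a stirred flask in which Jy is dosed at a steady rate over 64.0 min without added volume, worked up at 80 min | 80 min |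

    Jy + Lx → Lx + Yx (k1 = 4010 M⁻¹ h⁻¹)
    Lx + Yx ⇌ LxYx (K2 = 22 M⁻¹, k2 = 3170 M⁻¹ h⁻¹)
    Xa + LxYx ⇌ Lx + Ju (K3 = 0.61, k3 = 513 M⁻¹ h⁻¹)
    Lx + Rx → LxRx (k4 = 1.94 × 10⁵ M⁻¹ h⁻¹)

1. the set-up with the highest amount of Ju at the outlet or at the end, in percent of the Jy put in ("none" if the first two lie within 2 percentage points) (maple / larch / elm / birch / none)
2. amount of Ju at the outlet or at the end, in percent of the Jy put in, maple
3. amount of Ju at the outlet or at the end, in percent of the Jy put in, larch
4. amount of Ju at the outlet or at the end, in percent of the Jy put in, elm
5. amount of Ju at the outlet or at the end, in percent of the Jy put in, birch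

- the stated concentrations are those of everything mixed, before any reaction; amounts are the same in each set-up
- the feed brings no volume worth counting
- run time (larch): 80 min

Start with larch, the closed flask, where a hand reckoning can be closed. Rx is charged below Lx and, against Lx as charged, has a half-life near 0.692 min, short against the 80 min of the run. You therefore count a working catalyst of 0.222 mM, shared between Lx and LxYx. LxYx forms from Lx and Yx, and it leaves both backwards and onwards to Ju. Balance these flows, with Xa as charged and the return from Ju ignored, and the ratio of LxYx to Lx equals Yx divided by 0.0704 M. This is the loading concentration, the Yx level at which LxYx equals Lx, the Michaelis constant of this round.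

Now divide the rate of Ju by the rate of Jy loss, and time drops out. Taking Yx as the Jy lost and integrating, Ju as a share of the Jy charged is 0.280 times (u minus the fraction of Jy lost), where u is the natural logarithm of Jy charged over Jy left.

Next, bracket u. Counting Lx as the whole working catalyst gives an upper u of 1.19. Counting Lx at its share for Yx equal to the whole Jy charge gives a lower u of 0.397. These two estimates put Ju between 1.94% and 13.8%. Integrating the Jy loss over time lets you feed each bound back once, which narrows u to between 0.615 and 0.859. Your bracket for larch is then 4.36% to 7.92%.

The forecast names elm as best, with 5.9% for maple, 5.6% for larch, 23% for elm and 3.8% for birch, on the ground that “Contact time therefore decides the ranking”. Its larch figure lies above your lower bound and below your upper one.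

The simulation gives elm as best, with 5.92% for maple, 5.61% for larch, 23.1% for elm and 3.20% for birch. In birch the Xa step by itself relaxes with a half-life of 0.516 min at 80.0 min, short against the 80 min of the run, and beside that figure the loading concentration can be tried on the Yx of the moment. In larch at 80.0 min, Yx at 47.6% of the Jy charged gives 34.8% of the catalyst as LxYx, and the flask holds 35.7%. In birch at 80.0 min, Yx at 35.3% gives 29.5%, and the flask holds 30.1%.

The rate constants are made up; the run is a simulation.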